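**Retrosynthetic overview**
1. Target 28 ⇐ 27 ⇐ 26: the end-game is only C10 O-acetylation and removal of two orthogonal silyl ethers; the trans-lactone comes from oxidation of a C2–B bond next to a C1-acrylate (23).
2. 23 ⇐ 19 + methyl 2-bromoacrylate 20: a Pd-triggered 1,2-boronate shift in the 15-membered cyclic bis(alkenyl)borate 22 contracts it to the 14-membered carbocycle (C2–C3), forms C1–C15 and sets C1/C2. The carbocycle is formed first, the lactone second.
3. 19 ⇐ 16: C2 comes from cross-metathesis with a vinylboronate; the C3=C4 iodide from Negishi carboalumination–iodination.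
4. 16 ⇐ 5 ⇐ hex-1-en-5-yne: two rounds of Cr-catalysed asymmetric propargylation of an enal (C10, then C6), O-silylation and Zr-catalysed methylalumination; all three E-trisubstituted alkenes arise from syn carboalumination.

Assumption: late intermediates carry cembrane locants (C1 = ring CH bearing C15, C2 = O–CH, methyls on C4/C8/C12, C15(=C17H2)–C16(=O)); B(mac) is the boronic ester of cis-1,2-dimethylacenaphthene-1,2-diol; each chiral catalyst is used as the enantiomer that gives the drawn configuration.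

**Route**

Step 1
Reactants: 1 hex-1-en-5-yne
Product: 4 (2E)-3-methylhepta-2,6-dien-1-ol, via alkenyldimethylalane 2 (not isolated), via lithium alkenylaluminate 3 (not isolated)
Conditions: Me3Al (2 equiv), Cp2ZrCl2 (0.25 equiv), CH2Cl2, 0 °C→rt; evaporate; n-BuLi, THF, −78 °C; (CH2O)n, rt; aq. HCl
Reagents that add atoms: trimethylaluminium (C[Al](C)C); paraformaldehyde (C=O)
Why: Zr-catalysed Negishi carboalumination adds Me and Al syn across the terminal alkyne only (alkene inert), and the aluminate is hydroxymethylated with retention, fixing the C11=C12 E-geometry.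

Step 2
Reactants: 4 (2E)-3-methylhepta-2,6-dien-1-ol
Product: 5 (2E)-3-methylhepta-2,6-dienal
Conditions: MnO2 (15 equiv), CH2Cl2, rt
Reagents that add atoms: none
Why: MnO2 allylic oxidation stops at the enal and leaves alkene geometry and the terminal alkene untouched.

Step 3
Reactants: 5 (2E)-3-methylhepta-2,6-dienal; 6 propargyl bromide
Product: 7 triethyl{[(4S,5E)-6-methyldeca-5,9-dien-1-yn-4-yl]oxy}silane
Conditions: CrCl2 (10 mol %), chiral carbazole-bis(oxazoline) ligand (12 mol %), Mn (2 equiv), TESCl (1.5 equiv), iPr2NEt (0.3 equiv), THF, rt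
Reagents that add atoms: chlorotriethylsilane (CC[Si](Cl)(CC)CC)
Why: Catalytic asymmetric Nozaki–Hiyama propargylation: the propargyl/allenyl-Cr(III) species adds 1,2 to the enal, the chiral Cr complex sets C10 (S), and TESCl as turnover silylating agent delivers the alcohol already protected.

Step 4
Reactants: 7 triethyl{[(4S,5E)-6-methyldeca-5,9-dien-1-yn-4-yl]oxy}silane
Product: 10 (2E,5S,6E)-3,7-dimethyl-5-(triethylsilyloxy)undeca-2,6,10-trien-1-ol, via alkenylalane 8 (not isolated), via lithium aluminate 9 (not isolated)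
Conditions: Me3Al (2.5 equiv), Cp2ZrCl2 (0.3 equiv), CH2Cl2, 0 °C→rt; evaporate; n-BuLi, THF, −78 °C; (CH2O)n, rt; aq. Rochelle salt
Reagents that add atoms: trimethylaluminium (C[Al](C)C); paraformaldehyde (C=O)
Why: Second Negishi carboalumination–hydroxymethylation on the terminal alkyne (silyl ether and alkenes tolerated); syn addition sets the C7=C8 E-alkene.

Step 5
Reactants: 10 (2E,5S,6E)-3,7-dimethyl-5-(triethylsilyloxy)undeca-2,6,10-trien-1-ol
Product: 11 (2E,5S,6E)-3,7-dimethyl-5-(triethylsilyloxy)undeca-2,6,10-trienal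
Conditions: MnO2 (15 equiv), CH2Cl2, rt
Reagents that add atoms: none
Why: Chemoselective MnO2 oxidation of the primary allylic alcohol under neutral conditions that keep the TES ether.

Step 6
Reactants: 11 (2E,5S,6E)-3,7-dimethyl-5-(triethylsilyloxy)undeca-2,6,10-trienal; 6 propargyl bromide
Product: 13 (4S,5E,8S,9E)-6,10-dimethyl-8-(triethylsilyloxy)tetradeca-5,9,13-trien-1-yn-4-ol, via trimethylsilyl ether 12 (not isolated)
Conditions: CrCl2 (10 mol %), same chiral ligand (12 mol %), Mn (2 equiv), TMSCl (1.5 equiv), iPr2NEt (0.3 equiv), THF, rt; then K2CO3, MeOH, 0 °C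
Reagents that add atoms: none
Why: The same asymmetric Nozaki–Hiyama propargylation sets C6 (S) under catalyst control (the 1,5-remote C10 centre has little influence), and the labile TMS ether is methanolysed selectively beside the TES ether.

Step 7
Reactants: 13 (4S,5E,8S,9E)-6,10-dimethyl-8-(triethylsilyloxy)tetradeca-5,9,13-trien-1-yn-4-ol
Product: 14 (4S,5E,8S,9E)-4-(tert-butyldimethylsilyloxy)-6,10-dimethyl-8-(triethylsilyloxy)tetradeca-5,9,13-trien-1-yne
Conditions: TBSOTf, 2,6-lutidine, CH2Cl2, −78 °C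
Reagents that add atoms: tert-butyldimethylsilyl triflate (CC(C)(C)[Si](C)(C)OS(=O)(=O)C(F)(F)F)
Why: Silylation gives a TBS ether orthogonal to the more labile allylic TES ether, which is what later distinguishes C6–O from C10–O.

Step 8
Reactants: 14 (4S,5E,8S,9E)-4-(tert-butyldimethylsilyloxy)-6,10-dimethyl-8-(triethylsilyloxy)tetradeca-5,9,13-trien-1-yne
Product: 16 (1E,4S,5E,8S,9E)-4-(tert-butyldimethylsilyloxy)-1-iodo-2,6,10-trimethyl-8-(triethylsilyloxy)tetradeca-1,5,9,13-tetraene, via alkenylalane 15 (not isolated)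
Conditions: Me3Al (3 equiv), Cp2ZrCl2 (0.3 equiv), CH2Cl2, 0 °C→rt; I2, THF, −30 °C; aq. Na2S2O3/NaHCO3
Reagents that add atoms: trimethylaluminium (C[Al](C)C); iodine (II)
Why: Negishi carboalumination followed by iodinolysis with retention gives the (E)-2-methyl-1-iodoalkene (I cis to Me), i.e. the C3=C4 unit.

Step 9
Reactants: 17 potassium vinyltrifluoroborate
Product: 18 vinyl-B(mac) (8-ethenyl-6b,9a-dimethyl-6b,9a-dihydroacenaphtho[1,2-d][1,3,2]dioxaborole)
Conditions: mac-diol (1 equiv), TMSCl (3 equiv), MeCN, rt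
Reagents that add atoms: cis-1,2-dimethylacenaphthene-1,2-diol, mac-diol (O[C@]1(C)c2cccc3cccc(c23)[C@]1(C)O)
Why: TMSCl abstracts fluoride from the trifluoroborate and the freed boron halide is esterified by the diol (standard trifluoroborate-to-boronic ester exchange).

Step 10
Reactants: 16 (1E,4S,5E,8S,9E)-4-(tert-butyldimethylsilyloxy)-1-iodo-2,6,10-trimethyl-8-(triethylsilyloxy)tetradeca-1,5,9,13-tetraene; 18 vinyl-B(mac)
Product: 19 (1E,5E,7S,9E,11S,13E)-11-(tert-butyldimethylsilyloxy)-14-iodo-5,9,13-trimethyl-7-(triethylsilyloxy)tetradeca-1,5,9,13-tetraen-1-yl-B(mac)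
Conditions: Grubbs II (5 mol %), 18 (2.5 equiv), CH2Cl2, 40 °C
Reagents that add atoms: none
Why: Olefin cross-metathesis of the only monosubstituted alkene with the vinylboronate is E-selective; the trisubstituted alkenes and the alkenyl iodide do not engage.

Step 11
Reactants: 19 (1E,5E,7S,9E,11S,13E)-11-(tert-butyldimethylsilyloxy)-14-iodo-5,9,13-trimethyl-7-(triethylsilyloxy)tetradeca-1,5,9,13-tetraen-1-yl-B(mac); 20 methyl 2-bromoacrylate
Product: 23 methyl 2-[(1S,2S,3E,6S,7E,10S,11E)-2-B(mac)-6-(tert-butyldimethylsilyloxy)-4,8,12-trimethyl-10-(triethylsilyloxy)cyclotetradeca-3,7,11-trien-1-yl]prop-2-enoate, via alkenyllithium 21 (not isolated), via cyclic bis(alkenyl)borate 22 (not isolated)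
Conditions: t-BuLi (2.05 equiv), THF/Et2O 4:1, 1 mM, −100→−20 °C; concentrate to 0.05 M; Pd(OAc)2 (5 mol %), (Sp,Sp)-MandyPhos (6 mol %), KOTf (2 equiv), 20 (1.5 equiv), THF, 40 °C
Reagents that add atoms: none
Why: Proposed new method: I/Li exchange (faster than t-BuLi addition to the hindered boronic ester, as in in-situ-quench borylations) gives alkenyllithium 21, which closes onto boron to the 15-membered bis(alkenyl)borate 22; the L*Pd(II)(α-acrylyl) species from oxidative addition of 20 binds the less hindered C1=C2 π-bond and triggers anti 1,2-migration of the C3 alkenyl group from B to C2 (ring contraction 15→14) with C1–Pd bond formation, and reductive elimination makes C1–C15; anti addition across the E-alkene fixes the 1,2-trans relationship and the MandyPhos antipode sets the absolute configuration (1S,2S by CIP with boron, the same spatial arrangement as 1R,2S in the lactone); the closest known reaction is the intermolecular Pd/MandyPhos conjunctive cross-coupling of bis(alkenyl) and β-substituted alkenyl-B(mac) ate complexes with C(sp2) triflates or bromides.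

Step 12
Reactants: 23 methyl 2-[(1S,2S,3E,6S,7E,10S,11E)-2-B(mac)-6-(tert-butyldimethylsilyloxy)-4,8,12-trimethyl-10-(triethylsilyloxy)cyclotetradeca-3,7,11-trien-1-yl]prop-2-enoate
Product: 26 (1R,2S,3E,6S,7E,10S,11E)-6-(tert-butyldimethylsilyloxy)-10-hydroxycembra-3,7,11,15(17)-tetraen-16,2-olide, via hydroxy ester 24 (not isolated), via bis-silyl lactone 25 (not isolated)
Conditions: NaBO3·4H2O (5 equiv), THF/H2O, rt; then PPTS (0.3 equiv), MeOH/CH2Cl2, rt
Reagents that add atoms: sodium perborate ([Na+].O[B-](O)(O)OO)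
Why: Perborate oxidises the C2–B bond with retention (boron-to-oxygen 1,2-shift) without attacking the acrylate, the γ-hydroxy α-methylene ester closes to the trans-fused lactone, and PPTS/MeOH cleaves the allylic TES ether while the TBS ether survives.

Step 13
Reactants: 26 (1R,2S,3E,6S,7E,10S,11E)-6-(tert-butyldimethylsilyloxy)-10-hydroxycembra-3,7,11,15(17)-tetraen-16,2-olide
Product: 27 (1R,2S,3E,6S,7E,10S,11E)-10-acetoxy-6-(tert-butyldimethylsilyloxy)cembra-3,7,11,15(17)-tetraen-16,2-olide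
Conditions: Ac2O, pyridine, DMAP (cat.), CH2Cl2, 0 °C→rt
Reagents that add atoms: acetic anhydride (CC(=O)OC(C)=O)
Why: DMAP-catalysed acetylation of the only free hydroxyl (C10).

Step 14
Reactants: 27 (1R,2S,3E,6S,7E,10S,11E)-10-acetoxy-6-(tert-butyldimethylsilyloxy)cembra-3,7,11,15(17)-tetraen-16,2-olide
Product: 28 (1R,2S,3E,6S,7E,10S,11E)-10-acetoxy-6-hydroxycembra-3,7,11,15(17)-tetraen-16,2-olide (CNP0406430.1)
Conditions: HF·pyridine, pyridine/THF, 0 °C→rt
Reagents that add atoms: none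
Why: Buffered fluoride desilylation removes the TBS ether without acyl migration, lactone opening or conjugate addition to the α-methylene lactone.

**Compound list**
1 | hex-1-en-5-yne | C=CCCC#C | starting material
2 | (E)-dimethyl(2-methylhexa-1,5-dien-1-yl)alumane | C[Al](C)/C=C(\C)CCC=C | intermediate
3 | lithium (E)-butyldimethyl(2-methylhexa-1,5-dien-1-yl)aluminate | [Li+].CCCC[Al-](C)(C)/C=C(\C)CCC=C | intermediate
4 | (2E)-3-methylhepta-2,6-dien-1-ol | OC/C=C(\C)CCC=C | intermediate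
5 | (2E)-3-methylhepta-2,6-dienal | O=C/C=C(\C)CCC=C | intermediate
6 | propargyl bromide (3-bromoprop-1-yne) | C#CCBr | starting material
7 | triethyl{[(4S,5E)-6-methyldeca-5,9-dien-1-yn-4-yl]oxy}silane | C#CC[C@H](O[Si](CC)(CC)CC)/C=C(\C)CCC=C | intermediate
8 | dimethyl[(1E,4S,5E)-2,6-dimethyl-4-(triethylsilyloxy)deca-1,5,9-trien-1-yl]alumane | C[Al](C)/C=C(\C)C[C@H](O[Si](CC)(CC)CC)/C=C(\C)CCC=C | intermediate
9 | lithium butyldimethyl[(1E,4S,5E)-2,6-dimethyl-4-(triethylsilyloxy)deca-1,5,9-trien-1-yl]aluminate | [Li+].CCCC[Al-](C)(C)/C=C(\C)C[C@H](O[Si](CC)(CC)CC)/C=C(\C)CCC=C | intermediate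
10 | (2E,5S,6E)-3,7-dimethyl-5-(triethylsilyloxy)undeca-2,6,10-trien-1-ol | OC/C=C(\C)C[C@H](O[Si](CC)(CC)CC)/C=C(\C)CCC=C | intermediate
11 | (2E,5S,6E)-3,7-dimethyl-5-(triethylsilyloxy)undeca-2,6,10-trienal | O=C/C=C(\C)C[C@H](O[Si](CC)(CC)CC)/C=C(\C)CCC=C | intermediate
12 | 4-O-trimethylsilyl ether of 13 | C#CC[C@H](O[Si](C)(C)C)/C=C(\C)C[C@H](O[Si](CC)(CC)CC)/C=C(\C)CCC=C | intermediate
13 | (4S,5E,8S,9E)-6,10-dimethyl-8-(triethylsilyloxy)tetradeca-5,9,13-trien-1-yn-4-ol | C#CC[C@H](O)/C=C(\C)C[C@H](O[Si](CC)(CC)CC)/C=C(\C)CCC=C | intermediate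
14 | (4S,5E,8S,9E)-4-(tert-butyldimethylsilyloxy)-6,10-dimethyl-8-(triethylsilyloxy)tetradeca-5,9,13-trien-1-yne | C#CC[C@H](O[Si](C)(C)C(C)(C)C)/C=C(\C)C[C@H](O[Si](CC)(CC)CC)/C=C(\C)CCC=C | intermediate
15 | dimethyl[(1E,4S,5E,8S,9E)-4-(tert-butyldimethylsilyloxy)-2,6,10-trimethyl-8-(triethylsilyloxy)tetradeca-1,5,9,13-tetraen-1-yl]alumane | C[Al](C)/C=C(\C)C[C@H](O[Si](C)(C)C(C)(C)C)/C=C(\C)C[C@H](O[Si](CC)(CC)CC)/C=C(\C)CCC=C | intermediate
16 | (1E,4S,5E,8S,9E)-4-(tert-butyldimethylsilyloxy)-1-iodo-2,6,10-trimethyl-8-(triethylsilyloxy)tetradeca-1,5,9,13-tetraene | I/C=C(\C)C[C@H](O[Si](C)(C)C(C)(C)C)/C=C(\C)C[C@H](O[Si](CC)(CC)CC)/C=C(\C)CCC=C | intermediate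
17 | potassium vinyltrifluoroborate | [K+].C=C[B-](F)(F)F | starting material
18 | vinyl-B(mac), 8-ethenyl-6b,9a-dimethyl-6b,9a-dihydroacenaphtho[1,2-d][1,3,2]dioxaborole | C=CB1O[C@]2(C)c3cccc4cccc(c34)[C@]2(C)O1 | intermediate
19 | (1E,5E,7S,9E,11S,13E)-11-(tert-butyldimethylsilyloxy)-14-iodo-5,9,13-trimethyl-7-(triethylsilyloxy)tetradeca-1,5,9,13-tetraen-1-yl-B(mac) | I/C=C(\C)C[C@H](O[Si](C)(C)C(C)(C)C)/C=C(\C)C[C@H](O[Si](CC)(CC)CC)/C=C(\C)CC/C=C/B1O[C@]2(C)c3cccc4cccc(c34)[C@]2(C)O1 | intermediate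
20 | methyl 2-bromoacrylate | C=C(Br)C(=O)OC | starting material
21 | (E)-alkenyllithium derived from 19 (Li in place of I) | [Li]/C=C(\C)C[C@H](O[Si](C)(C)C(C)(C)C)/C=C(\C)C[C@H](O[Si](CC)(CC)CC)/C=C(\C)CC/C=C/B1O[C@]2(C)c3cccc4cccc(c34)[C@]2(C)O1 | intermediate
22 | lithium 15-membered cyclic bis(alkenyl) mac-borate (boron bridging C2 and C3; 1E,3E,7E,11E; 6S,10S) | [Li+].[B-]12(O[C@]3(C)c4cccc5cccc(c45)[C@]3(C)O1)/C=C(\C)C[C@H](O[Si](C)(C)C(C)(C)C)/C=C(\C)C[C@H](O[Si](CC)(CC)CC)/C=C(\C)CC/C=C/2 | intermediate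
23 | methyl 2-[(1S,2S,3E,6S,7E,10S,11E)-2-B(mac)-6-(tert-butyldimethylsilyloxy)-4,8,12-trimethyl-10-(triethylsilyloxy)cyclotetradeca-3,7,11-trien-1-yl]prop-2-enoate | B1(O[C@]2(C)c3cccc4cccc(c34)[C@]2(C)O1)[C@H]5/C=C(\C)C[C@H](O[Si](C)(C)C(C)(C)C)/C=C(\C)C[C@H](O[Si](CC)(CC)CC)/C=C(\C)CC[C@@H]5C(=C)C(=O)OC | intermediate
24 | methyl 2-[(1R,2S,3E,6S,7E,10S,11E)-6-(tert-butyldimethylsilyloxy)-2-hydroxy-4,8,12-trimethyl-10-(triethylsilyloxy)cyclotetradeca-3,7,11-trien-1-yl]prop-2-enoate | O[C@H]1/C=C(\C)C[C@H](O[Si](C)(C)C(C)(C)C)/C=C(\C)C[C@H](O[Si](CC)(CC)CC)/C=C(\C)CC[C@@H]1C(=C)C(=O)OC | intermediate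
25 | (1R,2S,3E,6S,7E,10S,11E)-6-(tert-butyldimethylsilyloxy)-10-(triethylsilyloxy)cembra-3,7,11,15(17)-tetraen-16,2-olide | C=C1C(=O)O[C@H]2/C=C(\C)C[C@H](O[Si](C)(C)C(C)(C)C)/C=C(\C)C[C@H](O[Si](CC)(CC)CC)/C=C(\C)CC[C@H]12 | intermediate
26 | (1R,2S,3E,6S,7E,10S,11E)-6-(tert-butyldimethylsilyloxy)-10-hydroxycembra-3,7,11,15(17)-tetraen-16,2-olide | C=C1C(=O)O[C@H]2/C=C(\C)C[C@H](O[Si](C)(C)C(C)(C)C)/C=C(\C)C[C@H](O)/C=C(\C)CC[C@H]12 | intermediate
27 | (1R,2S,3E,6S,7E,10S,11E)-10-acetoxy-6-(tert-butyldimethylsilyloxy)cembra-3,7,11,15(17)-tetraen-16,2-olide | C=C1C(=O)O[C@H]2/C=C(\C)C[C@H](O[Si](C)(C)C(C)(C)C)/C=C(\C)C[C@H](OC(C)=O)/C=C(\C)CC[C@H]12 | intermediate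
28 | (1R,2S,3E,6S,7E,10S,11E)-10-acetoxy-6-hydroxycembra-3,7,11,15(17)-tetraen-16,2-olide (CNP0406430.1) | C=C1C(=O)O[C@H]2/C=C(\C)C[C@H](O)/C=C(\C)C[C@H](OC(C)=O)/C=C(\C)CC[C@H]12 | target

**Step count**
Total steps: 14. Longest linear sequence: 13 (steps 1–8 and 10–14; step 9 is a one-step side branch).

**Three steps most likely to fail, with fallbacks**

Step 11 (the proposed new ring-contracting conjunctive coupling). The risks are t-BuLi attack at boron, oligomeric instead of cyclic ate complexes, direct Suzuki-type alkenyl transfer to Pd, and insufficient facial control. The fallback uses known chemistry, sets out from 14 and comes back at 25. Compound 14 is methylaluminated as in step 8 to alane 15, converted with n-BuLi into the lithium aluminate F1 and hydroxymethylated with paraformaldehyde to the allylic alcohol F2. MnO2 then gives the C2 enal F3. Cross-metathesis of its terminal alkene with methyl 2-(bromomethyl)acrylate (Grubbs II) gives the (Z)-2-(bromomethyl)enoate F4. CrCl2-mediated Nozaki–Hiyama macrocyclisation (THF, high dilution, chiral sulfonamide ligand to bias the aldehyde face) follows, the chromium alkoxide lactonising in situ, and gives the cis-fused lactone F5; cis is the usual syn outcome for (Z)-2-(bromomethyl)enoates, and the (1R,2R) isomer is separated if face control is incomplete. LiOH opens F5 to the hydroxy acid F6, and Mitsunobu lactonisation (PPh3, DIAD) inverts C2 to give 25, which continues through the PPTS/MeOH stage of step 12.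

Step 10 (cross-metathesis with the non-standard vinyl-B(mac) partner in the presence of an alkenyl iodide; E/Z ratio and conversion are uncertain). The fallback sets out from 16 and comes back at 19. Cross-metathesis with commercial vinylboronic acid pinacol ester, the well-precedented partner, gives the pinacol boronate F7. Diethanolamine (Et2O, rt) converts it, with loss of pinacol, into the crystalline diethanolamine boronate F8. Stirring F8 with mac-diol in CH2Cl2/aq. NH4Cl releases diethanolamine and gives 19.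

Step 6 (second asymmetric propargylation, on a hindered β,β-disubstituted enal with a remote stereocentre; ee/dr may be moderate). The fallback sets out from 11 and comes back at 14. A titanium-mediated acetate aldol addition of N-acetyl-(4R)-4-isopropylthiazolidine-2-thione (TiCl4, iPr2NEt, CH2Cl2, −78 °C; auxiliary antipode chosen for 6S) gives the aldol adduct F9. TBSOTf/2,6-lutidine gives the silyl ether F10. DIBAL-H (−78 °C) cleaves the auxiliary to the β-silyloxy aldehyde F11. Ohira–Bestmann homologation (dimethyl 1-diazo-2-oxopropylphosphonate, K2CO3, MeOH) gives 14.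

**Further compounds**
F1 | step 11 | lithium butyldimethyl[(1E,4S,5E,8S,9E)-4-(tert-butyldimethylsilyloxy)-2,6,10-trimethyl-8-(triethylsilyloxy)tetradeca-1,5,9,13-tetraen-1-yl]aluminate | [Li+].CCCC[Al-](C)(C)/C=C(\C)C[C@H](O[Si](C)(C)C(C)(C)C)/C=C(\C)C[C@H](O[Si](CC)(CC)CC)/C=C(\C)CCC=C
F2 | step 11 | (2E,5S,6E,9S,10E)-5-(tert-butyldimethylsilyloxy)-3,7,11-trimethyl-9-(triethylsilyloxy)pentadeca-2,6,10,14-tetraen-1-ol | OC/C=C(\C)C[C@H](O[Si](C)(C)C(C)(C)C)/C=C(\C)C[C@H](O[Si](CC)(CC)CC)/C=C(\C)CCC=C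
F3 | step 11 | (2E,5S,6E,9S,10E)-5-(tert-butyldimethylsilyloxy)-3,7,11-trimethyl-9-(triethylsilyloxy)pentadeca-2,6,10,14-tetraenal | O=C/C=C(\C)C[C@H](O[Si](C)(C)C(C)(C)C)/C=C(\C)C[C@H](O[Si](CC)(CC)CC)/C=C(\C)CCC=C
F4 | step 11 | methyl (2Z,6E,8S,10E,12S,14E)-2-(bromomethyl)-12-(tert-butyldimethylsilyloxy)-6,10,14-trimethyl-16-oxo-8-(triethylsilyloxy)hexadeca-2,6,10,14-tetraenoate | O=C/C=C(\C)C[C@H](O[Si](C)(C)C(C)(C)C)/C=C(\C)C[C@H](O[Si](CC)(CC)CC)/C=C(\C)CC/C=C(\CBr)C(=O)OC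
F5 | step 11 | (1R,2R,3E,6S,7E,10S,11E)-6-(tert-butyldimethylsilyloxy)-10-(triethylsilyloxy)cembra-3,7,11,15(17)-tetraen-16,2-olide (cis-fused, 2-epi-25) | C=C1C(=O)O[C@@H]2/C=C(\C)C[C@H](O[Si](C)(C)C(C)(C)C)/C=C(\C)C[C@H](O[Si](CC)(CC)CC)/C=C(\C)CC[C@H]12
F6 | step 11 | 2-[(1R,2R,3E,6S,7E,10S,11E)-6-(tert-butyldimethylsilyloxy)-2-hydroxy-4,8,12-trimethyl-10-(triethylsilyloxy)cyclotetradeca-3,7,11-trien-1-yl]prop-2-enoic acid | O[C@@H]1/C=C(\C)C[C@H](O[Si](C)(C)C(C)(C)C)/C=C(\C)C[C@H](O[Si](CC)(CC)CC)/C=C(\C)CC[C@@H]1C(=C)C(=O)O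
F7 | step 10 | 2-[(1E,5E,7S,9E,11S,13E)-11-(tert-butyldimethylsilyloxy)-14-iodo-5,9,13-trimethyl-7-(triethylsilyloxy)tetradeca-1,5,9,13-tetraen-1-yl]-4,4,5,5-tetramethyl-1,3,2-dioxaborolane | I/C=C(\C)C[C@H](O[Si](C)(C)C(C)(C)C)/C=C(\C)C[C@H](O[Si](CC)(CC)CC)/C=C(\C)CC/C=C/B1OC(C)(C)C(C)(C)O1
F8 | step 10 | diethanolamine (N→B) boronate of the same alkenyl group | I/C=C(\C)C[C@H](O[Si](C)(C)C(C)(C)C)/C=C(\C)C[C@H](O[Si](CC)(CC)CC)/C=C(\C)CC/C=C/[B-]12OCC[NH+]1CCO2
F9 | step 6 | (3S,4E,7S,8E)-3-hydroxy-5,9-dimethyl-1-[(4R)-4-isopropyl-2-thioxo-1,3-thiazolidin-3-yl]-7-(triethylsilyloxy)trideca-4,8,12-trien-1-one | S=C1SC[C@@H](C(C)C)N1C(=O)C[C@H](O)/C=C(\C)C[C@H](O[Si](CC)(CC)CC)/C=C(\C)CCC=C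
F10 | step 6 | 3-O-tert-butyldimethylsilyl ether of F9 | S=C1SC[C@@H](C(C)C)N1C(=O)C[C@H](O[Si](C)(C)C(C)(C)C)/C=C(\C)C[C@H](O[Si](CC)(CC)CC)/C=C(\C)CCC=C
F11 | step 6 | (3S,4E,7S,8E)-3-(tert-butyldimethylsilyloxy)-5,9-dimethyl-7-(triethylsilyloxy)trideca-4,8,12-trienal | O=CC[C@H](O[Si](C)(C)C(C)(C)C)/C=C(\C)C[C@H](O[Si](CC)(CC)CC)/C=C(\C)CCC=C
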